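In the 60.0 s of the south run, the very flask asked about, other capture product and target were read side by side.

| flask | solid substrate | first nucleophile | second nucleophile | remark | time |
|---|---|---|---|---|---|
| south | 20 mM | 30 mM | 80 mM | the very flask that is asked about, followed so far |  |
| flask | 20 mM | 30.0 mM | 80.0 mM |  | 8.0 min |

south run (percent of the solid substrate charged)

| time / s | other capture product / % | target / % | solid substrate / % |
|---|---|---|---|
| 12.0 | 1.1 | 5.8 | 68.8 |
| 25.0 | 4.1 | 17.9 | 41.1 |
| 30.0 | 1.4 | 20.9 | 33.2 |
| 50.0 | 3.8 | 37.6 | 0 |
| 60.0 | 2.7 | 40.7 | 0 |

(each reading ± 1 percentage point)

1. ratio of other capture product to target at 10 s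
2. ratio of other capture product to target at 1.0 min
3. ratio of other capture product to target at 8.0 min

The first row gives a ratio of 0.190, but its 1.1% of other capture product carries a scatter of 1 percentage point, so this end of the curve stays loose. From 25.0 s to 60.0 s target grows to twice its reading, while other capture product wanders between 1.4% and 4.1% without a clear trend. A second nucleophile lost early to its own decay step can account for that pattern. The solid column reads 0% at 50.0 s, and target then gains 3.1 points in the last interval, after 17 points in the one before.

The last two rows pooled give the late end, a ratio of 0.0830. Both captures draw on the same intermediate, at rates proportional to c(second nucleophile) and to c(first nucleophile) respectively. The decay step is first order, so c(second nucleophile) at each time scales with its charge. Taking c(first nucleophile) as its charge and holding the solid charge fixed, the late ratio divided by the ratio of the charges is the charge-scaled capture ratio 0.0311, a run-averaged reading for this solid charge and no rate-constant ratio of the two nucleophiles.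

This reckoning commits to about 0.190 at 10 s, loosely, and 0.0830 at both 1.0 min and 8.0 min. The forecast instead gives 0.13, 0.08 and 0.05, on the grounds that “The cumulative ratio therefore falls with time”.

The flask gives 0.305 at 10 s, 0.0787 at 1.0 min and 0.0765 at 8.0 min.

    starting material → intermediate (k = 0.120 s⁻¹)
    first nucleophile + intermediate → target (k = 830 L mol⁻¹ s⁻¹)
    second nucleophile + intermediate → other capture product (k = 170 L mol⁻¹ s⁻¹)
    intermediate → solvolysis product (k = 28.0 s⁻¹)
    second nucleophile → decomposed reagent (k = 0.0990 s⁻¹)
    solid substrate ⇌ starting material, rate k6*(cs6 - [starting material]) while solid is left; crystals form when [starting material] > cs6 (solubility = 10.0 mM, k = 0.0630 s⁻¹)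

Other capture product stands at 3.18% after 0.800 min and at 3.19% after 8.00 min, while second nucleophile is down to 0.815% of its charge at the earlier time. The final ratio scaled by the charges is 0.0287, beside 0.0311 from the readings. For the flask charged with 48 mM of second nucleophile, 0.0311 gives 0.0498, and that flask stands at 0.0470 at 8.0 min.

(Readings and results were computed for substances that don't exist; the scatter is artificial.)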